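Atom labels used throughout: ring O1, C2 (aryl), C3, C4 (OH), C5, C6 (arylethyl); chain on C3: C1'=C2'–C3'(–C3)–C4'H2–C5'(OH)–C6'H2–C7'H2–Ar. Piv = 2,2-dimethylpropanoyl.

## Analysis of the target

Blepharocalyxin C is one oxane ring (O1, C2–C6) carrying a 4-hydroxyphenyl group at C2, a branched C19 chain at C3, a free hydroxyl at C4 and a 2-(4-hydroxyphenyl)ethyl group at C6. There are six stereocentres, all S. On the ring the relations are 2,6-cis, 2,3-trans and 3,4-cis, so in the chair with the C2, C3 and C6 substituents equatorial the C4–OH is axial. The two chain stereocentres are the branching methine C3' and the carbinol C5'. Formally the molecule is two C19 1,7-diarylheptanoid units with the same (S)-configured ArCH2CH2–CH(O)–CH2 terminus, joined by the C3–C3' bond between two methine stereocentres. The sensitive groups are four free phenols, the C2–O1 benzylic ether para to a phenol (a quinone methide leaving-group array) and the electron-rich C1'=C2' hydroxystyrene. The hard parts are the C3–C3' bond with its exocyclic stereocentre C3', which no ring relays, and the axial C4–OH, which is the opposite of what oxocarbenium–alkene cyclisations deliver. The feature exploited here is the array C4(O)–C3–C3'–C2'=C1': once C4 is a ketone the styrene is γ,δ to it, which is the retron of a Claisen-type [3,3] shift, and the vicinal pair C3/C3' is exactly what such a shift sets.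

## Retrosynthetic reasoning

Target 23 is traced to pentaester 22 by cutting five O–acyl bonds. The four phenols and the C5' hydroxyl carry the same acyl group, so one reductive operation under non-acidic, non-basic work-up releases the target. The electron-poor aryl esters also keep every benzylic C–O bond of the route from ionising.

Alcohol 22 is traced to ketone 21 by removing the C4–H bond. The ring ketone places C2, C3 and C6 substituents equatorial, so a hindered hydride approaching along the equatorial trajectory gives the axial C4–OH. The ketone is also what makes the next disconnection possible.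

Ketone 21 is cut at C3–C3', with transposition of the alkene, into bicyclic dioxinone 11 and allylic alcohol 17 by way of acylketene 18, allyl β-keto ester 19 and β-keto acid 20. This bond is chosen because it divides the molecule into its two C19 halves, and because a suprafacial [3,3] shift copies the easily made C1' carbinol configuration of 17 onto C3'. C3 then becomes an enolisable centre whose configuration is set by protonation and equilibration. The forward step has to capture the ketene at the only free hydroxyl, rearrange the ester before its benzylic C–O bond ionises, and decarboxylate.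

Dioxinone 11 is cut at O1–C2 and C2–C3 into hydroxy-dioxinone 10 and aldehyde 5. A Lewis-acid-mediated oxocarbenium cyclisation onto the nucleophilic dioxinone carbon closes the ring 2,6-cis. It also leaves the C3 carboxyl and C4 oxygen masked in a form that opens thermally, so no separate activation of C3 is needed.

Hydroxy-dioxinone 10 is cut at the C5–C6 bond into silyl dienol ether 8 and aldehyde 3, with silyl ether 9 as the primary adduct. The forward reaction is a catalytic asymmetric vinylogous aldol addition that sets C6. Dienol ether 8 comes from dioxinone 6 through dienolate 7.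

Allylic alcohol 17 is cut at C1'–C2' into alkyne 14 and aldehyde 5, through alkenylborane 15 and alkenylzinc 16. A catalytic asymmetric alkenylzinc addition gives the E-alkene and the C1' carbinol in one operation.

Alkyne 14 is the ester of homopropargylic alcohol 13, which is cut at C4'–C5' back to aldehyde 3 (through borate 12) by catalytic asymmetric propargylation. The same aldehyde 3 therefore supplies both (S)-carbinols (C6 and C5') by attack on the same face, and aldehyde 5 supplies both C2 and C1'.

Aldehyde 3 comes from phenol-alcohol 1 through ester 2, and aldehyde 5 from phenol 4.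

## Alternatives that were turned down

Alternative 1: the textbook Prins cyclisation, cutting C2–C3 and C4–O. Aldehyde 5 and homoallylic alcohol A1 (which already contains the complete C3 side chain on an E-alkene) would condense in trifluoroacetic acid to the all-equatorial 4-trifluoroacetate A2. It was turned down for four reasons. The cation is trapped equatorially at C4, so A2 has the wrong C4 configuration and needs an extra inversion or oxidation–reduction sequence. A1 must already contain C3' as a doubly allylic methine in a skipped diene, so the hardest stereocentre is left unsolved and moved into a longer, isomerisation-prone linear sequence. A1 offers the oxocarbenium ion two π-nucleophiles, and the styrene competes with the intended alkene. The aryl-substituted oxocarbenium ion can also leak through 2-oxonia-Cope pathways.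

Alternative 2: the biomimetic union, cutting C3–C3' and O1–C2 at once. Two molecules of diol A3 would combine under acid. One ionises at its allylic C3–OH to an aryl-stabilised allyl cation. The styrene β-carbon of the second attacks it, and its own C5–OH closes onto the resulting benzylic cation. This is the shortest conceivable route, but it was turned down because three stereocentres would form with no controlling element. C3' arises by intermolecular attack on a planar, freely rotating allyl cation with only remote 1,3-induction from C5'. Face selection on an E-disubstituted styrene by its allylic hydroxyl is weak. The same molecule acts as electrophile and nucleophile, so self-cyclisation of the cation onto its own C5–OH, attack at C1 and oligomerisation of the still-reactive product all compete. The chosen route keeps the idea of joining two C19 halves but does it through an ordered pericyclic transition state.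

Alternative 3: conjugate addition, cutting the C3'–C2' bond. A styrylboron reagent would add under rhodium/chiral diene catalysis to enone A4 (ring C3 bearing CH=CH–C(=O)–CH2CH2Ar) to give diketone A5. It was turned down for three reasons. A4 has a C3–H that is α to the ring ketone and γ to the enone, so the alkene can migrate into conjugation with the ring and the ring can open by retro-oxa-Michael reaction. The catalyst would have to override the adjacent C3 centre. A5 has two ketones that need opposite kinds of control, equatorial delivery at C4 and acyclic 1,3-induction or a second chiral reagent at C5', which adds chemoselectivity problems and steps.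

Key step: step 10

Remark on stereochemical sense: the catalyst antipodes named ((R)-BINOL, (R)-TRIP, (−)-MIB) are those expected from the accepted transition-state models to give the configurations drawn; if a sense proved opposite, the antipodal catalyst would be used.
Remark on bookkeeping: metal alkoxide or phenoxide salts of a product that are only protonated on work-up are not numbered separately.

## Route

Step 1
Reactants: 1 3-(4-hydroxyphenyl)propan-1-ol
Product: 2 4-(3-hydroxypropyl)phenyl pivalate
Conditions: PivCl (1.05 equiv), K2CO3, acetone, 0 °C → rt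
Reagents that add atoms: pivaloyl chloride, CC(C)(C)C(Cl)=O
Why: Schotten–Baumann-type O-acylation; carbonate deprotonates only the phenol, and the hindered acid chloride reacts with phenoxide far faster than with the neutral primary alcohol, which should stay free.

Step 2
Reactants: 2 4-(3-hydroxypropyl)phenyl pivalate
Product: 3 4-(3-oxopropyl)phenyl pivalate
Conditions: TEMPO (10 mol %), PhI(OAc)2 (1.1 equiv), CH2Cl2, rt
Reagents that add atoms: none
Why: Oxoammonium (TEMPO) oxidation of a primary alcohol should stop at the aldehyde and leave the aryl ester untouched.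

Step 3
Reactants: 4 4-hydroxybenzaldehyde
Product: 5 4-formylphenyl pivalate
Conditions: PivCl, Et3N, CH2Cl2, 0 °C → rt
Reagents that add atoms: pivaloyl chloride, CC(C)(C)C(Cl)=O
Why: Standard phenol acylation; the acyloxy group makes this arene electronically neutral, so the benzylic C–O bonds later built on it (C2–O1, C1'–O) resist ionisation.

Step 4
Reactants: 6 2,2,6-trimethyl-4H-1,3-dioxin-4-one
Product: 8 silyl dienol ether 2,2-dimethyl-6-methylidene-4-(trimethylsilyloxy)-6H-1,3-dioxine, via lithium dienolate 7 (not isolated)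
Conditions: LDA (commercial solution, 1.1 equiv), THF, −78 °C; TMSCl
Reagents that add atoms: chlorotrimethylsilane, C[Si](C)(C)Cl
Why: Kinetic γ-deprotonation of the vinylogous ester and O-silylation give the cross-conjugated silyl dienol ether, the standard nucleophile for vinylogous Mukaiyama aldol reactions.

Step 5
Reactants: 8 silyl dienol ether; 3 4-(3-oxopropyl)phenyl pivalate
Product: 10 6-[(2S)-2-hydroxy-4-(4-pivaloyloxyphenyl)butyl]-2,2-dimethyl-4H-1,3-dioxin-4-one, via TMS ether 9 (not isolated)
Conditions: Ti(OiPr)4/(R)-BINOL (10 mol %), 4 Å MS, THF, −78 °C → rt; then dilute aq. HCl (cat.), THF, 0 °C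
Reagents that add atoms: none
Why: Catalytic asymmetric vinylogous Mukaiyama aldol reaction; the dienol ether reacts only at its γ-carbon, and the Ti(IV)–BINOL complex selects the aldehyde face to give the (S)-carbinol that becomes C6; mild acid removes the transferred silyl group.

Step 6
Reactants: 10 (S)-hydroxy-dioxinone; 5 4-formylphenyl pivalate
Product: 11 (5R,7S)-2,2-dimethyl-5-(4-pivaloyloxyphenyl)-7-[2-(4-pivaloyloxyphenyl)ethyl]-7,8-dihydro-4H,5H-pyrano[4,3-d][1,3]dioxin-4-one (5,7-cis)
Conditions: Sc(OTf)3 (10 mol %), CaSO4, CH2Cl2, −10 °C → rt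
Reagents that add atoms: none
Why: Lewis-acid-catalysed condensation to an (E)-oxocarbenium ion and Prins-type 6-endo attack by the nucleophilic dioxinone α-carbon, followed by proton loss; a chair-like transition state with both substituents pseudo-equatorial sets the new benzylic centre cis to C6 (the future 2,6-cis pair).

Step 7
Reactants: 3 4-(3-oxopropyl)phenyl pivalate
Product: 13 4-[(3S)-3-hydroxyhex-5-yn-1-yl]phenyl pivalate, via borate ester 12 (not isolated)
Conditions: allenyl-B(pin) (1.5 equiv), (R)-TRIP (5 mol %), 4 Å MS, toluene, −20 °C; aqueous work-up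
Reagents that add atoms: allenylboronic acid pinacol ester, C=C=CB1OC(C)(C)C(C)(C)O1
Why: Chiral phosphoric acid-catalysed propargylation through a closed six-membered SE2' transition state gives only the homopropargylic product; the catalyst selects the same aldehyde face as in step 5, giving the (S)-carbinol that becomes C5'.

Step 8
Reactants: 13 (S)-homopropargylic alcohol
Product: 14 (3S)-1-(4-pivaloyloxyphenyl)hex-5-yn-3-yl pivalate
Conditions: PivCl, pyridine, DMAP (cat.), CH2Cl2, rt
Reagents that add atoms: pivaloyl chloride, CC(C)(C)C(Cl)=O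
Why: Nucleophile-catalysed esterification; it blocks the C5' hydroxyl so that only the C1' hydroxyl can capture the ketene in step 10, and it uses the same group as the phenols so one final deprotection suffices.

Step 9
Reactants: 14 alkyne pivalate; 5 4-formylphenyl pivalate
Product: 17 (1S,2E,5S)-1-hydroxy-1,7-bis(4-pivaloyloxyphenyl)hept-2-en-5-yl pivalate, via alkenylborane 15 (not isolated), via alkenylzinc 16 (not isolated)
Conditions: Cy2BH (pre-formed, 1.05 equiv), toluene, 0 °C → rt; Et2Zn (1.1 equiv), −78 °C; (−)-MIB (5 mol %), then 5, −20 → 0 °C; water quench, Et3N-deactivated silica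
Reagents that add atoms: none
Why: Syn, anti-Markovnikov hydroboration fixes the E-alkene, boron-to-zinc transmetalation gives an alkenylzinc that tolerates the esters, and amino-alcohol-catalysed addition to the aldehyde (catalyst control, remote C5' has no influence) sets the 1'S carbinol.

Step 10
Reactants: 11 bicyclic dioxinone (1.2 equiv); 17 (1S,2E,5S)-allylic alcohol
Product: 21 (2S,3R,6S)-2-(4-pivaloyloxyphenyl)-6-[2-(4-pivaloyloxyphenyl)ethyl]-3-[(1E,3S,5S)-5-(pivaloyloxy)-1,7-bis(4-pivaloyloxyphenyl)hept-1-en-3-yl]oxan-4-one, via acylketene 18 (not isolated), via allyl β-keto ester 19 (not isolated), via β-keto acid 20 (not isolated)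
Conditions: degassed toluene, 110 °C, then 150 °C (sealed vessel, acid-free glassware)
Reagents that add atoms: none
Why: Thermal retro-[4+2] cleavage of 11 expels acetone and gives acylketene 18, which acylates the only free hydroxyl of 17 to give 19; the ester-enol tautomer of 19 then undergoes a Carroll [3,3] rearrangement (C3–C3' formed, C1'–O broken, alkene moved to C1'=C2') to β-keto acid 20, which loses CO2 through its cyclic six-membered transition state and ketonises to 21. The closest known reaction type is the thermal Carroll rearrangement of allyl β-keto esters made in situ from dioxinones and allylic alcohols, including α-substituted cyclic β-keto esters, together with 1,3-chirality transfer in Claisen rearrangements of secondary (E)-allylic esters. No ring of the product is closed in this step; the only cyclic array is the six-membered pericyclic transition state, and the oxane ring of 11 is carried through intact. C3' is controlled by the C1' carbinol: the shift is suprafacial across the allyl unit and the aryl group sits pseudo-equatorial, so the new bond forms on the face that C1'–O occupied and the (1'S, 2'E) ester gives (3'S) with an (E)-styrene, whichever enol face is attacked and whether the enol partner is chair- or boat-oriented. C3 is quaternary in 20 and becomes a methine only on decarboxylation; axial protonation of the C3=C4 enol and equilibration of this enolisable centre place the large substituent equatorial, trans to the C2 aryl group. C2 and C6 are not touched, and 2,6-cis is also the thermodynamic arrangement of this β-alkoxy ketone. The step needs the concerted shift to outrun heterolysis of the 1-arylallyl C–O bond (ion-pair 1,3-transposition or elimination); the electron-withdrawing pivaloyloxy group on that arene and the non-polar, neutral medium secure this, while the aryl group at C1' still lowers the pericyclic barrier through developing styrene conjugation. The step joins the two C19 halves, so after it the full C38 skeleton and five of the six stereocentres are in place.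

Step 11
Reactants: 21 ketone
Product: 22 (2S,3S,4S,6S)-2-(4-pivaloyloxyphenyl)-6-[2-(4-pivaloyloxyphenyl)ethyl]-3-[(1E,3S,5S)-5-(pivaloyloxy)-1,7-bis(4-pivaloyloxyphenyl)hept-1-en-3-yl]oxan-4-ol
Conditions: Li(s-Bu)3BH (L-Selectride, 1.2 equiv), THF, −78 °C; water quench (non-oxidative work-up)
Reagents that add atoms: none
Why: The bulky trialkylborohydride attacks the chair ketone along the equatorial trajectory, as with 2-alkylcyclohexanones, which should give the axial C4–OH cis to the C3 substituent; at −78 °C the ketone should react well ahead of the hindered pivalates.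

Step 12
Reactants: 22 pentapivalate
Product: 23 blepharocalyxin C
Conditions: DIBAL-H (15 equiv), CH2Cl2, −78 → 0 °C; aq. potassium sodium tartrate
Reagents that add atoms: none
Why: Reductive ester cleavage removes the four aryl pivalates and the C5' pivalate in one operation; the neutral tartrate work-up avoids the acid or hot base that would ionise the C2–O1 bond through a quinone methide.

## Compound list

1 | 3-(4-hydroxyphenyl)propan-1-ol | OCCCc1ccc(O)cc1 | starting material
2 | 4-(3-hydroxypropyl)phenyl pivalate | CC(C)(C)C(=O)Oc1ccc(CCCO)cc1 | intermediate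
3 | 4-(3-oxopropyl)phenyl pivalate | CC(C)(C)C(=O)Oc1ccc(CCC=O)cc1 | intermediate
4 | 4-hydroxybenzaldehyde | O=Cc1ccc(O)cc1 | starting material
5 | 4-formylphenyl pivalate | CC(C)(C)C(=O)Oc1ccc(C=O)cc1 | intermediate
6 | 2,2,6-trimethyl-4H-1,3-dioxin-4-one | CC1=CC(=O)OC(C)(C)O1 | starting material
7 | lithium 2,2-dimethyl-6-methylidene-6H-1,3-dioxin-4-olate (dienolate of 6) | [Li+].C=C1C=C([O-])OC(C)(C)O1 | intermediate
8 | 2,2-dimethyl-6-methylidene-4-(trimethylsilyloxy)-6H-1,3-dioxine | C=C1C=C(O[Si](C)(C)C)OC(C)(C)O1 | intermediate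
9 | 6-[(2S)-4-(4-pivaloyloxyphenyl)-2-(trimethylsilyloxy)butyl]-2,2-dimethyl-4H-1,3-dioxin-4-one | CC1(C)OC(C[C@@H](O[Si](C)(C)C)CCc2ccc(OC(=O)C(C)(C)C)cc2)=CC(=O)O1 | intermediate
10 | 6-[(2S)-2-hydroxy-4-(4-pivaloyloxyphenyl)butyl]-2,2-dimethyl-4H-1,3-dioxin-4-one | CC1(C)OC(C[C@@H](O)CCc2ccc(OC(=O)C(C)(C)C)cc2)=CC(=O)O1 | intermediate
11 | (5R,7S)-2,2-dimethyl-5-(4-pivaloyloxyphenyl)-7-[2-(4-pivaloyloxyphenyl)ethyl]-7,8-dihydro-4H,5H-pyrano[4,3-d][1,3]dioxin-4-one | CC1(C)OC2=C(C(=O)O1)[C@@H](c1ccc(OC(=O)C(C)(C)C)cc1)O[C@@H](CCc1ccc(OC(=O)C(C)(C)C)cc1)C2 | intermediate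
12 | pinacol borate ester of 13 [(3S)-3-(4,4,5,5-tetramethyl-1,3,2-dioxaborolan-2-yloxy)-1-(4-pivaloyloxyphenyl)hex-5-yne] | C#CC[C@@H](OB1OC(C)(C)C(C)(C)O1)CCc1ccc(OC(=O)C(C)(C)C)cc1 | intermediate
13 | 4-[(3S)-3-hydroxyhex-5-yn-1-yl]phenyl pivalate | C#CC[C@@H](O)CCc1ccc(OC(=O)C(C)(C)C)cc1 | intermediate
14 | (3S)-1-(4-pivaloyloxyphenyl)hex-5-yn-3-yl pivalate | C#CC[C@@H](OC(=O)C(C)(C)C)CCc1ccc(OC(=O)C(C)(C)C)cc1 | intermediate
15 | dicyclohexyl[(1E,4S)-4-(pivaloyloxy)-6-(4-pivaloyloxyphenyl)hex-1-en-1-yl]borane | C1CCCCC1B(/C=C/C[C@@H](OC(=O)C(C)(C)C)CCc1ccc(OC(=O)C(C)(C)C)cc1)C1CCCCC1 | intermediate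
16 | ethyl[(1E,4S)-4-(pivaloyloxy)-6-(4-pivaloyloxyphenyl)hex-1-en-1-yl]zinc | CC[Zn]/C=C/C[C@@H](OC(=O)C(C)(C)C)CCc1ccc(OC(=O)C(C)(C)C)cc1 | intermediate
17 | (1S,2E,5S)-1-hydroxy-1,7-bis(4-pivaloyloxyphenyl)hept-2-en-5-yl pivalate | O[C@H](c1ccc(OC(=O)C(C)(C)C)cc1)/C=C/C[C@@H](OC(=O)C(C)(C)C)CCc1ccc(OC(=O)C(C)(C)C)cc1 | intermediate
18 | (2R,6S)-3-(oxomethylidene)-2-(4-pivaloyloxyphenyl)-6-[2-(4-pivaloyloxyphenyl)ethyl]oxan-4-one (acylketene) | O=C=C1[C@@H](c2ccc(OC(=O)C(C)(C)C)cc2)O[C@@H](CCc2ccc(OC(=O)C(C)(C)C)cc2)CC1=O | intermediate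
19 | (1S,2E,5S)-5-(pivaloyloxy)-1,7-bis(4-pivaloyloxyphenyl)hept-2-en-1-yl (2R,6S)-4-hydroxy-2-(4-pivaloyloxyphenyl)-6-[2-(4-pivaloyloxyphenyl)ethyl]-5,6-dihydro-2H-pyran-3-carboxylate (β-keto ester, drawn as its enol) | OC1=C(C(=O)O[C@H](c2ccc(OC(=O)C(C)(C)C)cc2)/C=C/C[C@@H](OC(=O)C(C)(C)C)CCc2ccc(OC(=O)C(C)(C)C)cc2)[C@@H](c2ccc(OC(=O)C(C)(C)C)cc2)O[C@@H](CCc2ccc(OC(=O)C(C)(C)C)cc2)C1 | intermediate
20 | 2,6-cis-4-oxo-2-(4-pivaloyloxyphenyl)-6-[2-(4-pivaloyloxyphenyl)ethyl]-3-[(1E,3S,5S)-5-(pivaloyloxy)-1,7-bis(4-pivaloyloxyphenyl)hept-1-en-3-yl]oxane-3-carboxylic acid (new C3–C3' bond trans to the C2 aryl group; this C3 configuration is erased on decarboxylation) | CC(C)(C)C(=O)Oc1ccc(/C=C/[C@H](C[C@@H](OC(=O)C(C)(C)C)CCc2ccc(OC(=O)C(C)(C)C)cc2)[C@]2(C(=O)O)[C@@H](c3ccc(OC(=O)C(C)(C)C)cc3)O[C@@H](CCc3ccc(OC(=O)C(C)(C)C)cc3)CC2=O)cc1 | intermediate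
21 | (2S,3R,6S)-2-(4-pivaloyloxyphenyl)-6-[2-(4-pivaloyloxyphenyl)ethyl]-3-[(1E,3S,5S)-5-(pivaloyloxy)-1,7-bis(4-pivaloyloxyphenyl)hept-1-en-3-yl]oxan-4-one | CC(C)(C)C(=O)Oc1ccc(/C=C/[C@H](C[C@@H](OC(=O)C(C)(C)C)CCc2ccc(OC(=O)C(C)(C)C)cc2)[C@@H]2[C@@H](c3ccc(OC(=O)C(C)(C)C)cc3)O[C@@H](CCc3ccc(OC(=O)C(C)(C)C)cc3)CC2=O)cc1 | intermediate
22 | (2S,3S,4S,6S)-2-(4-pivaloyloxyphenyl)-6-[2-(4-pivaloyloxyphenyl)ethyl]-3-[(1E,3S,5S)-5-(pivaloyloxy)-1,7-bis(4-pivaloyloxyphenyl)hept-1-en-3-yl]oxan-4-ol | CC(C)(C)C(=O)Oc1ccc(/C=C/[C@H](C[C@@H](OC(=O)C(C)(C)C)CCc2ccc(OC(=O)C(C)(C)C)cc2)[C@@H]2[C@@H](c3ccc(OC(=O)C(C)(C)C)cc3)O[C@@H](CCc3ccc(OC(=O)C(C)(C)C)cc3)C[C@@H]2O)cc1 | intermediate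
23 | blepharocalyxin C, (2S,3S,4S,6S)-2-(4-hydroxyphenyl)-6-[2-(4-hydroxyphenyl)ethyl]-3-[(1E,3S,5S)-5-hydroxy-1,7-bis(4-hydroxyphenyl)hept-1-en-3-yl]oxan-4-ol | Oc1ccc(/C=C/[C@H](C[C@@H](O)CCc2ccc(O)cc2)[C@@H]2[C@@H](c3ccc(O)cc3)O[C@@H](CCc3ccc(O)cc3)C[C@@H]2O)cc1 | target

## Step count and least certain steps

Total step count: 12. Longest linear sequence: 8 steps (1, 2, 7, 8, 9, 10, 11, 12).

Step 10 (key step). The most likely failure is heterolysis of the C1'–O bond of ester 19 before the concerted shift. An ion pair would recombine with 1,3-transposition and loss of stereochemical information, or eliminate to a diene. The second risk is that the temperature needed for rearrangement of this congested ester promotes retro-oxa-Michael or retro-aldol opening of the β-alkoxy ketone. The fallback makes the same bond by an intermolecular Tsuji–Trost alkylation. It sets out from 11 and 17 and returns at 21. Dioxinone 11 would be heated with tert-butanol in toluene to give the tert-butyl β-keto ester F1. Alcohol 17 would be converted with methyl chloroformate and pyridine into the allylic methyl carbonate F2. Pd(0)/phosphine in THF at room temperature should alkylate the stabilised enolate of F1 at the allyl terminus remote from the arene, keeping styrene conjugation. Double inversion places the new bond on the face the carbonate occupied, the same sense as the suprafacial shift, and gives the C-allylated tert-butyl ester F3. Trifluoroacetic acid in CH2Cl2 at 0 °C → rt would then cleave the tert-butyl ester and decarboxylate to 21.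

Step 9. The risks are competing ethyl transfer from zinc, incomplete facial control at C1', and acid-promoted allylic transposition of the 1-arylallyl alcohol during work-up or chromatography. The fallback builds 17 by cross-metathesis of two separately secured pieces. It sets out from 14 and 5 and returns at 17. Alkyne 14 would be semi-hydrogenated (H2, Pb-poisoned Pd/CaCO3, quinoline) to the terminal alkene (3S)-1-(4-pivaloyloxyphenyl)hex-5-en-3-yl pivalate F4. Aldehyde 5 with vinylmagnesium bromide at −78 °C would give racemic 1-(4-pivaloyloxyphenyl)prop-2-en-1-ol F5. Lipase-catalysed acylation (Candida antarctica lipase B, vinyl acetate) consumes the (R)-enantiomer and leaves the (S)-alcohol F6. Cross-metathesis of F4 with F6 (second-generation isopropoxystyrene-chelated Ru catalyst, CH2Cl2, 40 °C) should give the E-alkene 17.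

Step 6. The risks are slow oxocarbenium formation from the conjugated aryl aldehyde, with acetal formation or erosion of the cis selectivity. The fallback builds the ring by a Knoevenagel/oxa-Michael (Maitland–Japp) sequence. It sets out from 3 and 5 and returns at 19. Aldehyde 3 with 1-methoxy-1,3-bis(trimethylsilyloxy)buta-1,3-diene under the Ti(IV)–BINOL catalysis of step 5 would give methyl (5S)-5-hydroxy-3-oxo-7-(4-pivaloyloxyphenyl)heptanoate F7. Lewis-acid-mediated condensation of F7 with 5 should give the 2,6-cis methyl 4-oxo-oxane-3-carboxylate F8 (enolised). DMAP-catalysed transesterification of F8 with 17 in toluene at 100 °C, with removal of methanol, gives 19, which continues to 21 under the conditions of step 10.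

Step 11. The risks are hydride attack on the aryl ester carbonyls and loss of equatorial-attack selectivity because of the large neighbouring C3 substituent. The fallback uses inversion instead of reagent-controlled delivery. It sets out from 21 and returns at 23. NaBH4/CeCl3 in MeOH/THF at −40 °C (axial attack by a small hydride) would give the equatorial C4 epimer of 22, alcohol F9. Mitsunobu reaction with chloroacetic acid (PPh3, DIAD, toluene) inverts C4 to the axial chloroacetate F10. F10 is then submitted to the conditions of step 12, which cleave the chloroacetate together with the pivalates and give 23.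

## Further compounds

F1 | step 10 | tert-butyl (2R,6S)-4-hydroxy-2-(4-pivaloyloxyphenyl)-6-[2-(4-pivaloyloxyphenyl)ethyl]-5,6-dihydro-2H-pyran-3-carboxylate (β-keto ester, enol form) | OC1=C(C(=O)OC(C)(C)C)[C@@H](c2ccc(OC(=O)C(C)(C)C)cc2)O[C@@H](CCc2ccc(OC(=O)C(C)(C)C)cc2)C1
F2 | step 10 | (1S,2E,5S)-1-(methoxycarbonyloxy)-1,7-bis(4-pivaloyloxyphenyl)hept-2-en-5-yl pivalate | COC(=O)O[C@H](c1ccc(OC(=O)C(C)(C)C)cc1)/C=C/C[C@@H](OC(=O)C(C)(C)C)CCc1ccc(OC(=O)C(C)(C)C)cc1
F3 | step 10 | tert-butyl 2,6-cis-4-oxo-2-(4-pivaloyloxyphenyl)-6-[2-(4-pivaloyloxyphenyl)ethyl]-3-[(1E,3S,5S)-5-(pivaloyloxy)-1,7-bis(4-pivaloyloxyphenyl)hept-1-en-3-yl]oxane-3-carboxylate | CC(C)(C)C(=O)Oc1ccc(/C=C/[C@H](C[C@@H](OC(=O)C(C)(C)C)CCc2ccc(OC(=O)C(C)(C)C)cc2)[C@]2(C(=O)OC(C)(C)C)[C@@H](c3ccc(OC(=O)C(C)(C)C)cc3)O[C@@H](CCc3ccc(OC(=O)C(C)(C)C)cc3)CC2=O)cc1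
F4 | step 9 | (3S)-1-(4-pivaloyloxyphenyl)hex-5-en-3-yl pivalate | C=CC[C@@H](OC(=O)C(C)(C)C)CCc1ccc(OC(=O)C(C)(C)C)cc1
F5 | step 9 | racemic 1-(4-pivaloyloxyphenyl)prop-2-en-1-ol | OC(C=C)c1ccc(OC(=O)C(C)(C)C)cc1
F6 | step 9 | (1S)-1-(4-pivaloyloxyphenyl)prop-2-en-1-ol | O[C@H](c1ccc(OC(=O)C(C)(C)C)cc1)C=C
F7 | step 6 | methyl (5S)-5-hydroxy-3-oxo-7-(4-pivaloyloxyphenyl)heptanoate | COC(=O)CC(=O)C[C@@H](O)CCc1ccc(OC(=O)C(C)(C)C)cc1
F8 | step 6 | methyl (2R,6S)-4-hydroxy-2-(4-pivaloyloxyphenyl)-6-[2-(4-pivaloyloxyphenyl)ethyl]-5,6-dihydro-2H-pyran-3-carboxylate (β-keto ester, enol form) | OC1=C(C(=O)OC)[C@@H](c2ccc(OC(=O)C(C)(C)C)cc2)O[C@@H](CCc2ccc(OC(=O)C(C)(C)C)cc2)C1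
F9 | step 11 | (2S,3S,4R,6S)-C4 epimer of 22 (equatorial alcohol) | CC(C)(C)C(=O)Oc1ccc(/C=C/[C@H](C[C@@H](OC(=O)C(C)(C)C)CCc2ccc(OC(=O)C(C)(C)C)cc2)[C@@H]2[C@@H](c3ccc(OC(=O)C(C)(C)C)cc3)O[C@@H](CCc3ccc(OC(=O)C(C)(C)C)cc3)C[C@H]2O)cc1
F10 | step 11 | axial 4-O-chloroacetate of 22 | CC(C)(C)C(=O)Oc1ccc(/C=C/[C@H](C[C@@H](OC(=O)C(C)(C)C)CCc2ccc(OC(=O)C(C)(C)C)cc2)[C@@H]2[C@@H](c3ccc(OC(=O)C(C)(C)C)cc3)O[C@@H](CCc3ccc(OC(=O)C(C)(C)C)cc3)C[C@@H]2OC(=O)CCl)cc1
A1 | alternative 1 | homoallylic alcohol carrying the complete side chain [ArCH2CH2CH(OH)CH2CH=CH–CH(CH=CHAr)CH2CH(OPiv)CH2CH2Ar, Ar = 4-pivaloyloxyphenyl] | O[C@@H](CCc1ccc(OC(=O)C(C)(C)C)cc1)C/C=C/[C@H](/C=C/c1ccc(OC(=O)C(C)(C)C)cc1)C[C@@H](OC(=O)C(C)(C)C)CCc1ccc(OC(=O)C(C)(C)C)cc1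
A2 | alternative 1 | all-equatorial 4-trifluoroacetate (C4 epimer series of 22) | CC(C)(C)C(=O)Oc1ccc(/C=C/[C@H](C[C@@H](OC(=O)C(C)(C)C)CCc2ccc(OC(=O)C(C)(C)C)cc2)[C@@H]2[C@@H](c3ccc(OC(=O)C(C)(C)C)cc3)O[C@@H](CCc3ccc(OC(=O)C(C)(C)C)cc3)C[C@H]2OC(=O)C(F)(F)F)cc1
A3 | alternative 2 | (1E,3S,5S)-1,7-bis(4-hydroxyphenyl)hept-1-ene-3,5-diol | Oc1ccc(/C=C/[C@@H](O)C[C@@H](O)CCc2ccc(O)cc2)cc1
A4 | alternative 3 | 2,3-trans-2,6-cis-3-[(1E)-3-oxo-5-(4-pivaloyloxyphenyl)pent-1-en-1-yl]-2-(4-pivaloyloxyphenyl)-6-[2-(4-pivaloyloxyphenyl)ethyl]oxan-4-one | O=C(CCc1ccc(OC(=O)C(C)(C)C)cc1)/C=C/[C@@H]1[C@@H](c2ccc(OC(=O)C(C)(C)C)cc2)O[C@@H](CCc2ccc(OC(=O)C(C)(C)C)cc2)CC1=O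
A5 | alternative 3 | diketone, 3-[(1E,3S)-5-oxo-1,7-bis(4-pivaloyloxyphenyl)hept-1-en-3-yl] analogue of 21 | CC(C)(C)C(=O)Oc1ccc(/C=C/[C@H](CC(=O)CCc2ccc(OC(=O)C(C)(C)C)cc2)[C@@H]2[C@@H](c3ccc(OC(=O)C(C)(C)C)cc3)O[C@@H](CCc3ccc(OC(=O)C(C)(C)C)cc3)CC2=O)cc1
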